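**Retrosynthetic overview**

- Atom numbers follow the labdane skeleton (ring A = C1–C5 and C10, ring B = C5–C10, C17 = exocyclic CH2 on C8, C11 = acetoxy carbon). The side chain is cut at C11–C12 (vinylogous Mukaiyama aldol, then O-acetylation), which leads back to albicanal and albicanol.
- Ring A of albicanol is given a temporary C3 ketone and C2 methyl ester (later removed by Krapcho and Wolff–Kishner steps), so that C2 can be an electrophilic radical centre.
- Key disconnection: C1–C2 (closes ring A first) and C9–C10 (closes ring B second) in one Mn(OAc)3/Cu(OAc)2 oxidative radical bicyclization of an acyclic β-keto ester, which also sets C10 and C9 and creates the C8=C17 methylene.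
- Enabling feature: the quaternary, methyl-bearing C10 lies between C1 (a CH2 of ring A) and C9, and C8 carries the one-carbon branch C17. C10 can therefore be the inner carbon of an isopropenyl group on C5 with C1 as its CH2 end, and C8=C9 a methyl-bearing E alkene; a C2 radical attacking C1 passes the radical to C10, then to C8, where it ends as the exocyclic methylene.
- The precursor comes from (S)-carvone, which supplies C5 (the only stereocentre carried in), the isopropenyl group, the site of the C4 gem-dimethyl group and the C3 carbonyl, by 6,6-dimethylation, conjugate reduction and oxidative ring opening.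

Key step: step 8

**Route**

Step 1
Reactants: 1 (S)-(+)-carvone
Product: 3 6,6-dimethylcarvone [(5R)-2,6,6-trimethyl-5-(prop-1-en-2-yl)cyclohex-2-en-1-one], via 6-methylcarvone 2 (not isolated)
Conditions: LiN(i-Pr)2 (1.1 equiv), THF, −78 °C, then MeI, −78 → 0 °C; recool, LiN(i-Pr)2 (1.3 equiv), −78 °C, then MeI, DMPU, −78 °C → rt
Reagents that add atoms: iodomethane, CI
Why: kinetic deprotonation of the cross-conjugated enone at the α′ carbon (the later C4) and SN2 methylation, run twice (enolate alkylation), should build the gem-dimethyl group next to the isopropenyl-bearing stereocentre (the later C5), which is not acidic and keeps its configuration.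

Step 2
Reactants: 3 6,6-dimethylcarvone
Product: 4 (3R,6RS)-2,2,6-trimethyl-3-(prop-1-en-2-yl)cyclohexan-1-one
Conditions: Li[HB(s-Bu)3] (1.1 equiv), THF, −78 °C; then H2O
Reagents that add atoms: none
Why: conjugate hydride reduction of the β-unsubstituted enone by the bulky trialkylborohydride (1,2-attack is blocked by the flanking quaternary carbon) should saturate the ring double bond without touching the isopropenyl group; the new methyl-bearing centre forms as a mixture, which does not matter because step 3 destroys it.

Step 3
Reactants: 4 (3R,6RS)-2,2,6-trimethyl-3-(prop-1-en-2-yl)cyclohexan-1-one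
Product: 5 (3R)-2,2-dimethyl-6-oxo-3-(prop-1-en-2-yl)heptanoic acid
Conditions: KOt-Bu (3 equiv), O2 (1 atm), t-BuOH/DME, 0 °C → rt; then cold dilute HCl
Reagents that add atoms: dioxygen, O=O
Why: the ketone can enolise only toward the methyl-bearing carbon, and autoxidation of that enolate to the α-hydroperoxy ketone followed by base-induced C–C cleavage (oxidative cleavage of an α-branched ketone) should open the ring to the methyl ketone and the carboxylic acid without touching the stereocentre.

Step 4
Reactants: 5 (3R)-2,2-dimethyl-6-oxo-3-(prop-1-en-2-yl)heptanoic acid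
Product: 6 (3R,6E)-8-ethoxy-2,2,6-trimethyl-8-oxo-3-(prop-1-en-2-yl)oct-6-enoic acid
Conditions: (EtO)2P(O)CH2CO2Et (2.5 equiv), NaH (3.6 equiv), THF, 0 → 50 °C; cold dilute HCl; chromatography to remove the Z isomer
Reagents that add atoms: triethyl phosphonoacetate, CCOC(=O)CP(=O)(OCC)OCC
Why: Horner–Wadsworth–Emmons olefination of the methyl ketone (the acid travels as its inert sodium carboxylate) should give mainly the thermodynamically preferred E trisubstituted enoate, whose geometry later fixes the configuration at C9.

Step 5
Reactants: 6 (3R,6E)-8-ethoxy-2,2,6-trimethyl-8-oxo-3-(prop-1-en-2-yl)oct-6-enoic acid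
Product: 7 (3R,6E)-8-hydroxy-2,2,6-trimethyl-3-(prop-1-en-2-yl)oct-6-enoic acid
Conditions: i-Bu2AlH (4 equiv), CH2Cl2, −78 → −30 °C; aq. potassium sodium tartrate, then cold dilute HCl
Reagents that add atoms: none
Why: the first equivalent turns the hindered acid into an aluminium carboxylate that should resist reduction at low temperature, while the conjugated ethyl ester undergoes 1,2-reduction to the allylic alcohol (hydride reduction of an enoate) with the alkene geometry retained.

Step 6
Reactants: 7 (3R,6E)-8-hydroxy-2,2,6-trimethyl-3-(prop-1-en-2-yl)oct-6-enoic acid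
Product: 8 (3R,6E)-8-(acetyloxy)-2,2,6-trimethyl-3-(prop-1-en-2-yl)oct-6-enoic acid
Conditions: Ac2O (3 equiv), pyridine, DMAP (cat.), CH2Cl2, 0 °C → rt; aqueous work-up
Reagents that add atoms: acetic anhydride, CC(=O)OC(C)=O
Why: DMAP-catalysed acylation of the primary allylic alcohol gives an acetate that should survive the acetic acid medium of the key step, and any mixed anhydride formed at the hindered acid is hydrolysed back during work-up.

Step 7
Reactants: 8 (3R,6E)-8-(acetyloxy)-2,2,6-trimethyl-3-(prop-1-en-2-yl)oct-6-enoic acid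
Product: 10 methyl (5R,8E)-10-(acetyloxy)-4,4,8-trimethyl-3-oxo-5-(prop-1-en-2-yl)dec-8-enoate, via acyl imidazolide 9 (not isolated)
Conditions: CDI (1.2 equiv), THF, rt; then KO2CCH2CO2Me (2 equiv), MgCl2 (2 equiv), Et3N, MeCN, rt → 50 °C; dilute HCl
Reagents that add atoms: methyl potassium malonate, COC(=O)CC(=O)[O-].[K+]
Why: activation of the acid as its imidazolide and C-acylation of the magnesium enolate of the malonate half-ester, which loses CO2 on acidic work-up (malonate half-ester homologation to a β-keto ester), is known for α,α-disubstituted acids and should leave the acetate and both alkenes untouched.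

Step 8
Reactants: 10 methyl (5R,8E)-10-(acetyloxy)-4,4,8-trimethyl-3-oxo-5-(prop-1-en-2-yl)dec-8-enoate
Product: 11 methyl (2RS,4aR,8S,8aS)-8-(acetoxymethyl)-4,4,8a-trimethyl-7-methylidene-3-oxodecahydronaphthalene-2-carboxylate (trans-decalin; labdane positions: C2 ester, C3 ketone, C8 exocyclic methylene, C9 CH2OAc)
Conditions: Mn(OAc)3·2H2O (2.2 equiv), Cu(OAc)2·H2O (1 equiv), degassed AcOH (0.02 M), rt → 40 °C
Reagents that add atoms: none
Why: Mn(OAc)3 oxidises the enol of the β-keto ester to an electrophilic, manganese-bound C2 radical, which adds to the terminal C1 of the isopropenyl group (6-endo-trig, ring A, new bond C1–C2) to give the tertiary C10 radical; this adds to C9 of the E trisubstituted alkene (6-endo-trig, ring B, new bond C9–C10), and the tertiary C8 radical is trapped by Cu(OAc)2 as an alkylcopper species that loses a hydrogen of the C8 methyl group to give the exocyclic methylene. The closest known reaction type is the oxidative free-radical polycyclization of unsaturated β-keto esters with Mn(OAc)3/Cu(OAc)2, which closes cyclohexanone rings 6-endo onto 1,1-disubstituted alkenes and carries the resulting tertiary radical into a second 6-endo closure. C10 is controlled by the carvone-derived C5 centre: its chain sits equatorially on the chair of ring A and reaches the planar C10 radical through a chair transition state that should give the trans ring fusion (C10 methyl axial, anti to H-5). C9 is controlled by the E geometry of the C8=C9 bond, which places C11 equatorial in that chair (H-9 anti to the C10 methyl); the C2 centre forms as a mixture or as the enol and is removed in step 9. The step needs 6-endo rather than 5-exo attack in the first closure, which the ketone inside the forming ring, the tertiary radical that results and the crowding at C10 should secure, and it needs the C10 radical to cyclise before it is oxidised, which the low Cu(OAc)2 concentration and the six-atom tether should secure. It also needs hydrogen loss from the methyl group and not from ring positions, which the preference of the copper-mediated elimination for the least hindered β-hydrogen should provide, with any endocyclic isomers removed on AgNO3-impregnated silica.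

Step 9
Reactants: 11 bicyclic β-keto ester
Product: 12 [(1S,4aR,8aS)-5,5,8a-trimethyl-2-methylidene-6-oxodecahydronaphthalen-1-yl]methyl acetate
Conditions: LiCl (3 equiv), H2O (2 equiv), DMSO, 150 °C
Reagents that add atoms: none
Why: Krapcho dealkoxycarbonylation (chloride attack on the ester methyl, loss of CO2, protonation of the ketone enolate) should remove the C2 ester and with it the C2 stereocentre, and partial loss of the acetate would be harmless because step 10 cleaves it anyway.

Step 10
Reactants: 12 [(1S,4aR,8aS)-5,5,8a-trimethyl-2-methylidene-6-oxodecahydronaphthalen-1-yl]methyl acetate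
Product: 14 albicanol {[(1S,4aS,8aS)-5,5,8a-trimethyl-2-methylidenedecahydronaphthalen-1-yl]methanol}, via hydroxy hydrazone 13 (not isolated)
Conditions: N2H4·H2O (10 equiv), KOH (6 equiv), diethylene glycol, 130 °C, then distil to 200 °C, under N2
Reagents that add atoms: none
Why: Wolff–Kishner reduction (Huang-Minlon procedure) of the C3 ketone through its hydrazone is a standard deoxygenation of 4,4-dimethyl-3-keto terpenoids, the hot hydroxide also saponifies the acetate, and the unactivated exocyclic alkene and the three stereocentres, none of them now α to a carbonyl, should survive.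

Step 11
Reactants: 14 albicanol
Product: 15 albicanal [(1S,4aS,8aS)-5,5,8a-trimethyl-2-methylidenedecahydronaphthalene-1-carbaldehyde]
Conditions: Dess–Martin periodinane (1.3 equiv), NaHCO3, CH2Cl2, 0 °C → rt; used at once
Reagents that add atoms: none
Why: buffered Dess–Martin oxidation of the hindered primary alcohol stops at the aldehyde under near-neutral conditions, which should keep the epimerisable C9 centre and the β,γ-position of the double bond intact.

Step 12
Reactants: 16 methyl 3-methylbut-2-enoate
Product: 17 [(1-methoxy-3-methylbuta-1,3-dien-1-yl)oxy]trimethylsilane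
Conditions: LiN(i-Pr)2 (1.1 equiv), THF, −78 °C; Me3SiCl, −78 °C → rt; distillation
Reagents that add atoms: chlorotrimethylsilane, C[Si](C)(C)Cl
Why: γ-deprotonation of the ester gives the extended enolate, which is silylated on oxygen to the silyl dienol ether (silyl ketene acetal formation).

Step 13
Reactants: 15 albicanal; 17 [(1-methoxy-3-methylbuta-1,3-dien-1-yl)oxy]trimethylsilane
Product: 18 methyl (2E,5S)-5-hydroxy-3-methyl-5-[(1S,4aS,8aS)-5,5,8a-trimethyl-2-methylidenedecahydronaphthalen-1-yl]pent-2-enoate
Conditions: BF3·OEt2 (1.2 equiv), CH2Cl2, −78 °C; aq. NaHCO3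
Reagents that add atoms: none
Why: vinylogous Mukaiyama aldol addition through the γ-carbon of the dienol ether in an open transition state, in which Felkin–Anh attack anti to the quaternary C10 (C8 near the carbonyl oxygen, H-9 near the incoming nucleophile) should set the 11S carbinol and reaction through the s-trans diene should give the 2E enoate, any 2Z isomer lactonising and being separated.

Step 14
Reactants: 18 methyl (2E,5S)-5-hydroxy-3-methyl-5-[(1S,4aS,8aS)-5,5,8a-trimethyl-2-methylidenedecahydronaphthalen-1-yl]pent-2-enoate
Product: 19 methyl (2E,5S)-5-(acetyloxy)-3-methyl-5-[(1S,4aS,8aS)-5,5,8a-trimethyl-2-methylidenedecahydronaphthalen-1-yl]pent-2-enoate (target)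
Conditions: Ac2O (3 equiv), DMAP (0.2 equiv), pyridine, CH2Cl2, 0 °C → rt
Reagents that add atoms: acetic anhydride, CC(=O)OC(C)=O
Why: DMAP-catalysed acetylation of the secondary alcohol under mild, weakly basic conditions should avoid elimination of the new acetate toward the dienoate and leave the four stereocentres and the E alkene unchanged.

**Compound list**

1 | (S)-(+)-carvone, (5S)-2-methyl-5-(prop-1-en-2-yl)cyclohex-2-en-1-one | CC1=CC[C@@H](CC1=O)C(C)=C | starting material
2 | 6-methylcarvone, (5S,6RS)-2,6-dimethyl-5-(prop-1-en-2-yl)cyclohex-2-en-1-one (formed in situ) | CC1=CC[C@H](C(C)=C)C(C)C1=O | intermediate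
3 | 6,6-dimethylcarvone, (5R)-2,6,6-trimethyl-5-(prop-1-en-2-yl)cyclohex-2-en-1-one | CC1=CC[C@H](C(C)=C)C(C)(C)C1=O | intermediate
4 | (3R,6RS)-2,2,6-trimethyl-3-(prop-1-en-2-yl)cyclohexan-1-one | CC1CC[C@H](C(C)=C)C(C)(C)C1=O | intermediate
5 | (3R)-2,2-dimethyl-6-oxo-3-(prop-1-en-2-yl)heptanoic acid | CC(=O)CC[C@H](C(C)=C)C(C)(C)C(=O)O | intermediate
6 | (3R,6E)-8-ethoxy-2,2,6-trimethyl-8-oxo-3-(prop-1-en-2-yl)oct-6-enoic acid | CCOC(=O)/C=C(\C)CC[C@H](C(C)=C)C(C)(C)C(=O)O | intermediate
7 | (3R,6E)-8-hydroxy-2,2,6-trimethyl-3-(prop-1-en-2-yl)oct-6-enoic acid | OC/C=C(\C)CC[C@H](C(C)=C)C(C)(C)C(=O)O | intermediate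
8 | (3R,6E)-8-(acetyloxy)-2,2,6-trimethyl-3-(prop-1-en-2-yl)oct-6-enoic acid | CC(=O)OC/C=C(\C)CC[C@H](C(C)=C)C(C)(C)C(=O)O | intermediate
9 | acyl imidazolide of 8, (2E,6R)-8-(1H-imidazol-1-yl)-3,7,7-trimethyl-8-oxo-6-(prop-1-en-2-yl)oct-2-en-1-yl acetate (formed in situ) | CC(=O)OC/C=C(\C)CC[C@H](C(C)=C)C(C)(C)C(=O)n1ccnc1 | intermediate
10 | methyl (5R,8E)-10-(acetyloxy)-4,4,8-trimethyl-3-oxo-5-(prop-1-en-2-yl)dec-8-enoate | CC(=O)OC/C=C(\C)CC[C@H](C(C)=C)C(C)(C)C(=O)CC(=O)OC | intermediate
11 | methyl (2RS,4aR,8S,8aS)-8-(acetoxymethyl)-4,4,8a-trimethyl-7-methylidene-3-oxodecahydronaphthalene-2-carboxylate | C=C1CC[C@H]2C(C)(C)C(=O)C(C(=O)OC)C[C@]2(C)[C@H]1COC(C)=O | intermediate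
12 | [(1S,4aR,8aS)-5,5,8a-trimethyl-2-methylidene-6-oxodecahydronaphthalen-1-yl]methyl acetate | C=C1CC[C@H]2C(C)(C)C(=O)CC[C@]2(C)[C@H]1COC(C)=O | intermediate
13 | [(1S,4aR,8aS)-6-hydrazinylidene-5,5,8a-trimethyl-2-methylidenedecahydronaphthalen-1-yl]methanol (formed in situ) | C=C1CC[C@H]2C(C)(C)C(=NN)CC[C@]2(C)[C@H]1CO | intermediate
14 | albicanol, [(1S,4aS,8aS)-5,5,8a-trimethyl-2-methylidenedecahydronaphthalen-1-yl]methanol | C=C1CC[C@H]2C(C)(C)CCC[C@]2(C)[C@H]1CO | intermediate
15 | albicanal, (1S,4aS,8aS)-5,5,8a-trimethyl-2-methylidenedecahydronaphthalene-1-carbaldehyde | C=C1CC[C@H]2C(C)(C)CCC[C@]2(C)[C@H]1C=O | intermediate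
16 | methyl 3-methylbut-2-enoate | COC(=O)C=C(C)C | starting material
17 | [(1-methoxy-3-methylbuta-1,3-dien-1-yl)oxy]trimethylsilane | COC(=CC(C)=C)O[Si](C)(C)C | intermediate
18 | methyl (2E,5S)-5-hydroxy-3-methyl-5-[(1S,4aS,8aS)-5,5,8a-trimethyl-2-methylidenedecahydronaphthalen-1-yl]pent-2-enoate | C=C1CC[C@H]2C(C)(C)CCC[C@]2(C)[C@H]1[C@H](C/C(C)=C/C(=O)OC)O | intermediate
19 | methyl (2E,5S)-5-(acetyloxy)-3-methyl-5-[(1S,4aS,8aS)-5,5,8a-trimethyl-2-methylidenedecahydronaphthalen-1-yl]pent-2-enoate | C=C1CC[C@H]2C(C)(C)CCC[C@]2(C)[C@H]1[C@H](C/C(C)=C/C(=O)OC)OC(C)=O | target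

**Step count**

Total step count: 14. Longest linear sequence: 13 steps (steps 1–11, 13 and 14, from (S)-carvone); step 12 is a one-step side branch.

**Steps most likely to fail, with fallbacks**

1. Step 8 (key bicyclization). What may go wrong: the bicyclic β-keto ester still has an enolisable hydrogen at C2 and may be oxidised further by Mn(OAc)3 while substrate remains, and the C10 radical may be oxidised before ring B closes. The fallback blocks C2 instead of titrating the oxidant. Setting out from 10, chlorination at C2 with N-chlorosuccinimide would give the α-chloro β-keto ester methyl (2RS,5R,8E)-10-(acetyloxy)-2-chloro-4,4,8-trimethyl-3-oxo-5-(prop-1-en-2-yl)dec-8-enoate F1. The same Mn(OAc)3/Cu(OAc)2 treatment would then give the chlorinated bicycle methyl (2RS,4aR,8S,8aS)-8-(acetoxymethyl)-2-chloro-4,4,8a-trimethyl-7-methylidene-3-oxodecahydronaphthalene-2-carboxylate F2, which has no α-hydrogen and cannot be oxidised again. Zinc dust in acetic acid would remove the chlorine and bring the route back to 11.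

2. Step 4 (olefination). What may go wrong: low E/Z selectivity in the olefination of the methyl ketone, so that much material is lost as the Z isomer, which would lead to the wrong configuration at C9. The fallback replaces carbonyl olefination by a stereospecific carbometalation. Setting out from 5, esterification with Me3SiCHN2 in MeOH would give methyl (3R)-2,2-dimethyl-6-oxo-3-(prop-1-en-2-yl)heptanoate F3. Kinetic enol phosphate formation and elimination (LiN(i-Pr)2, ClP(O)(OEt)2, then more LiN(i-Pr)2) would give the terminal alkyne methyl (3R)-2,2-dimethyl-3-(prop-1-en-2-yl)hept-6-ynoate F4. Zirconium-catalysed syn-methylalumination (Me3Al, Cp2ZrCl2), then n-BuLi and paraformaldehyde, would give only the E allylic alcohol methyl (3R,6E)-8-hydroxy-2,2,6-trimethyl-3-(prop-1-en-2-yl)oct-6-enoate F5. Cleavage of the hindered methyl ester at the O-methyl carbon with LiI in hot pyridine would come back to 7.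

3. Step 13 (vinylogous aldol). What may go wrong: insufficient facial selectivity at the aldehyde carbon (C11), partial formation of the 2Z enoate, or Lewis-acid-induced migration of the exocyclic double bond into conjugation with the aldehyde. The fallback replaces the substrate-controlled aldol by a reagent-controlled propargylation and a stereospecific alkyne carbometalation. Setting out from 15, propargylation with allenylboronic acid pinacol ester under a chiral BINOL-derived phosphoric acid catalyst chosen to give the 11S carbinol would give the homopropargylic alcohol (1S)-1-[(1S,4aS,8aS)-5,5,8a-trimethyl-2-methylidenedecahydronaphthalen-1-yl]but-3-yn-1-ol F6. Methylalumination (Me3Al, Cp2ZrCl2) and iodinolysis would give the E vinyl iodide (1S,3E)-4-iodo-3-methyl-1-[(1S,4aS,8aS)-5,5,8a-trimethyl-2-methylidenedecahydronaphthalen-1-yl]but-3-en-1-ol F7. Pd(PPh3)4-catalysed methoxycarbonylation (CO, MeOH, Et3N) would come back to 18 with the double-bond geometry retained.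

**Further compounds**

F1 | step 8 | methyl (2RS,5R,8E)-10-(acetyloxy)-2-chloro-4,4,8-trimethyl-3-oxo-5-(prop-1-en-2-yl)dec-8-enoate | CC(=O)OC/C=C(\C)CC[C@H](C(C)=C)C(C)(C)C(=O)C(Cl)C(=O)OC
F2 | step 8 | methyl (2RS,4aR,8S,8aS)-8-(acetoxymethyl)-2-chloro-4,4,8a-trimethyl-7-methylidene-3-oxodecahydronaphthalene-2-carboxylate | C=C1CC[C@H]2C(C)(C)C(=O)C(Cl)(C(=O)OC)C[C@]2(C)[C@H]1COC(C)=O
F3 | step 4 | methyl (3R)-2,2-dimethyl-6-oxo-3-(prop-1-en-2-yl)heptanoate | CC(=O)CC[C@H](C(C)=C)C(C)(C)C(=O)OC
F4 | step 4 | methyl (3R)-2,2-dimethyl-3-(prop-1-en-2-yl)hept-6-ynoate | C#CCC[C@H](C(C)=C)C(C)(C)C(=O)OC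
F5 | step 4 | methyl (3R,6E)-8-hydroxy-2,2,6-trimethyl-3-(prop-1-en-2-yl)oct-6-enoate | OC/C=C(\C)CC[C@H](C(C)=C)C(C)(C)C(=O)OC
F6 | step 13 | (1S)-1-[(1S,4aS,8aS)-5,5,8a-trimethyl-2-methylidenedecahydronaphthalen-1-yl]but-3-yn-1-ol | C=C1CC[C@H]2C(C)(C)CCC[C@]2(C)[C@H]1[C@H](CC#C)O
F7 | step 13 | (1S,3E)-4-iodo-3-methyl-1-[(1S,4aS,8aS)-5,5,8a-trimethyl-2-methylidenedecahydronaphthalen-1-yl]but-3-en-1-ol | C=C1CC[C@H]2C(C)(C)CCC[C@]2(C)[C@H]1[C@H](C/C(C)=C/I)O
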